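**Plan** (azaphilone numbering: C1, O2, C3, C4, C4a, C5–C8, C8a)
1. Cuts: ring B at O2–C3 (lactol oxygen onto a C3≡C4 alkyne), ring A at C4a–C8a and C7–C8, the side chain at the alkyne–alkene bond.
2. Enabling feature: ring A is a 6-hydroxy-6-methylcyclohex-2-enone (C6=O, C4a=C5, tertiary C7–OH), i.e. a β-eliminated 7-oxanorbornanone, so C4a–C5–C6–C7 with the C7 oxygen is a 2-methyl-3-silyloxyfuran; C8 and C8a carry trans oxygens and C8a the formyl carbon C1, i.e. an (E)-2,3-dioxygenated acrolein.
3. Forward: furan (from ethyl lactate, a diyne and an iodoalkene) plus enal (from a glycerol acetal and (R)-3-hydroxybutanoic acid) → Diels–Alder (ring A skeleton with a temporary oxygen bridge) → fluoride opening of the bridge → gold-catalysed hydrative 6-endo closure of ring B → global deprotection.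
4. Stereochemistry: the C8/C8a trans relation comes from the E enal (suprafacial addition), their relation to C7 from endo approach, and C7–O from the bridge (racemic lactate converges in the planar furan).
5. The side-chain centre comes from (R)-3-hydroxybutanoic acid; the two facial adducts are diastereomers and are separated; C1 is set by anomeric equilibration.

Key step: step 12

Assumption: the 1R lactol (OH trans to the C8a hydroxyl) is taken to be the thermodynamically preferred anomer, reached by equilibration through the open hydroxy aldehyde.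

Step 1
Reactants: 1 ethyl 2-hydroxypropanoate (racemic ethyl lactate)
Product: 2 2-hydroxy-N-methoxy-N-methylpropanamide
Conditions: MeNHOMe·HCl, iPrMgCl (3.2 equiv), THF, −20 to 0 °C
Reagents that add atoms: N,O-dimethylhydroxylamine hydrochloride, CNOC.Cl
Why: Magnesium-amide aminolysis of the ester (Weinreb amide formation) is standard for lactate esters, and the stereocentre is irrelevant because C7 is planarised in step 6.

Step 2
Reactants: 2 2-hydroxy-N-methoxy-N-methylpropanamide; 3 1,4-bis(trimethylsilyl)buta-1,3-diyne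
Product: 5 2-hydroxy-7-(trimethylsilyl)hepta-4,6-diyn-3-one, via lithium (trimethylsilyl)butadiynide 4 (not isolated)
Conditions: 3, MeLi·LiBr, THF, −78 to −20 °C; then 2 (0.45 equiv), −78 to 0 °C; aq NH4Cl
Reagents that add atoms: none
Why: MeLi·LiBr removes one silyl group of 3 to give acetylide 4, one equivalent of which deprotonates the hydroxyl while the next adds to the amide, whose chelated tetrahedral adduct stops at the ketone (Weinreb ketone synthesis).

Step 3
Reactants: 5 2-hydroxy-7-(trimethylsilyl)hepta-4,6-diyn-3-one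
Product: 6 2-methyl-5-[(trimethylsilyl)ethynyl]furan-3(2H)-one
Conditions: (4-CF3C6H4)3PAuCl (2 mol %), AgOSO2CF3 (2 mol %), PhMe, 25 °C
Reagents that add atoms: none
Why: Cationic monovalent gold activates the ynone for 5-endo-dig attack of the hydroxyl on the alkyne carbon β to the carbonyl (hydroalkoxylation, the usual route from 2-hydroxy ynones to furan-3(2H)-ones), leaving the silyl-capped distal alkyne untouched.

Step 4
Reactants: 7 3,3-diethoxyprop-1-yne
Product: 9 (1E)-3,3-diethoxy-1-iodoprop-1-ene, via alkenylzirconocene chloride 8 (not isolated)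
Conditions: Cp2Zr(H)Cl, THF, 25 °C; then I2, 0 °C
Reagents that add atoms: iodine, II
Why: Hydrozirconation adds Zr–H syn with zirconium at the terminal carbon and iodinolysis proceeds with retention, which fixes the E geometry of the side-chain alkene.

Step 5
Reactants: 6 2-methyl-5-[(trimethylsilyl)ethynyl]furan-3(2H)-one; 9 (1E)-3,3-diethoxy-1-iodoprop-1-ene
Product: 11 5-[(3E)-5,5-diethoxypent-3-en-1-yn-1-yl]-2-methylfuran-3(2H)-one, via 5-ethynyl-2-methylfuran-3(2H)-one 10 (not isolated)
Conditions: PdCl2(PPh3)2 (3 mol %), CuI (6 mol %), CsF, H2O (2 equiv), Et3N, THF, 25 °C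
Reagents that add atoms: none
Why: Fluoride unmasks the terminal alkyne only in the presence of the catalysts, so that it is consumed at once in a Sonogashira coupling with retention of the E alkene geometry.

Step 6
Reactants: 11 5-[(3E)-5,5-diethoxypent-3-en-1-yn-1-yl]-2-methylfuran-3(2H)-one
Product: 13 tert-butyl({5-[(3E)-5,5-diethoxypent-3-en-1-yn-1-yl]-2-methylfuran-3-yl}oxy)dimethylsilane, via sodium furan-3-olate 12 (not isolated)
Conditions: NaN(SiMe3)2, THF, −78 °C; then TBSCl, −78 to 0 °C
Reagents that add atoms: tert-butyldimethylsilyl chloride, CC(C)(C)[Si](C)(C)Cl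
Why: Deprotonation at C7 gives the aromatic furan-3-olate, which is silylated on oxygen (silyl enol ether formation without a silyl triflate, so the acetal survives); the lactate stereocentre is erased here, so racemic 1 suffices.

Step 7
Reactants: 14 cis-2-phenyl-1,3-dioxan-5-ol
Product: 15 triethyl[(cis-2-phenyl-1,3-dioxan-5-yl)oxy]silane
Conditions: TESCl, imidazole, CH2Cl2, 0 °C
Reagents that add atoms: triethylsilyl chloride, CC[Si](Cl)(CC)CC
Why: Standard silylation of a secondary alcohol.

Step 8
Reactants: 15 triethyl[(cis-2-phenyl-1,3-dioxan-5-yl)oxy]silane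
Product: 16 2-[(triethylsilyl)oxy]propane-1,3-diol
Conditions: H2 (1 atm), Pd(OH)2/C, EtOAc, 25 °C
Reagents that add atoms: none
Why: Hydrogenolysis of the benzylidene acetal under neutral conditions frees both primary hydroxyls without touching the silyl ether.

Step 9
Reactants: 16 2-[(triethylsilyl)oxy]propane-1,3-diol
Product: 17 (2E)-3-hydroxy-2-[(triethylsilyl)oxy]prop-2-enal
Conditions: Dess–Martin periodinane (2.5 equiv), pyridine, CH2Cl2, 0 °C
Reagents that add atoms: none
Why: Double Dess–Martin oxidation of the 1,3-diol gives the 2-substituted malonaldehyde, which rests as the hydrogen-bonded enol with the hydroxyl cis to the formyl group.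

Step 10
Reactants: 18 (3R)-3-hydroxybutanoic acid
Product: 20 (3R)-3-[(tert-butyldimethylsilyl)oxy]butanoic acid, via silyl ester 19 (not isolated)
Conditions: TBSCl (2.2 equiv), imidazole, DMF, 25 °C; then K2CO3, MeOH–H2O, 0 °C; acidify
Reagents that add atoms: tert-butyldimethylsilyl chloride, CC(C)(C)[Si](C)(C)Cl
Why: Exhaustive silylation followed by selective cleavage of the labile silyl ester is the usual access to O-silyl β-hydroxy acids, and the stereocentre is not involved.

Step 11
Reactants: 17 (2E)-3-hydroxy-2-[(triethylsilyl)oxy]prop-2-enal; 20 (3R)-3-[(tert-butyldimethylsilyl)oxy]butanoic acid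
Product: 23 (1E)-3-oxo-2-[(triethylsilyl)oxy]prop-1-en-1-yl (3R)-3-[(tert-butyldimethylsilyl)oxy]butanoate, via acid chloride 21 (not isolated), via lithium enolate 22 (not isolated)
Conditions: 20, 1-chloro-N,N,2-trimethylprop-1-en-1-amine, CH2Cl2, 0 °C; 17, LiN(SiMe3)2, PhMe, −78 °C; mix, −78 to −40 °C
Reagents that add atoms: none
Why: O-acylation of the lithium-chelated, U-shaped malonaldehyde enolate by the acid chloride (made under neutral conditions) places the acyloxy group cis to the remaining formyl group, the known outcome of enol ester formation from chelated 1,3-dicarbonyl enolates; the two enolate oxygens are equivalent and the 2-substituent blocks C-acylation.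

Step 12
Reactants: 13 tert-butyl({5-[(3E)-5,5-diethoxypent-3-en-1-yn-1-yl]-2-methylfuran-3-yl}oxy)dimethylsilane; 23 (1E)-3-oxo-2-[(triethylsilyl)oxy]prop-1-en-1-yl (3R)-3-[(tert-butyldimethylsilyl)oxy]butanoate
Product: 24 endo cycloadduct (7-oxabicyclo[2.2.1]hept-5-ene with endo acyloxy on C8, endo formyl and exo OSiEt3 on C8a; full name in the compound list)
Conditions: PhMe (1 M), 2,6-di-tert-butyl-4-methylphenol (trace), 45 °C, dark
Reagents that add atoms: none
Why: Thermal normal-electron-demand [4+2] cycloaddition, asynchronous with the C7–C8 bond leading (C7 is the nucleophilic terminus of the 3-silyloxyfuran, C8 the β-carbon of the enal), so that C4a–C8a joins the alkynyl terminus to the formyl-bearing carbon; the closest known type is the Diels–Alder reaction of 3-silyloxy- and 3-alkoxyfurans with enals and acrylates. It closes carbocycle A by a suprafacial six-membered [4+2] closure and at the same time the temporary C7–O–C4a bridge of a 7-oxabicyclo[2.2.1]heptene. At C8 and C8a the E geometry of 23 is transferred suprafacially, which sets the trans relation of the two oxygens, and at C7 and C4a the furan oxygen stays syn to both new bonds. The relation of C8/C8a to C7 needs the formyl group and the cis acyloxy group endo: the Alder rule favours endo carbonyl groups, the exo position on C8 lies over the C7 methyl group so that only hydrogen fits there, and the exo silyloxy group on C8a meets only the slender alkynyl group. Regiochemistry is secured by the silyloxy group on C6, which directs the formyl-bearing carbon para to it. The remote butanoate stereocentre cannot bias the furan face, so both endo adducts are expected in comparable amounts; they are diastereomers and are separated in step 13.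

Step 13
Reactants: 24 endo cycloadduct
Product: 26 enynyl cyclohexenone aldehyde (ring A complete; full name in the compound list), via bicyclic ketone 25 (not isolated)
Conditions: Bu4NF (1.1 equiv), AcOH (1.1 equiv), THF, −78 °C; then Et3N, 0 °C; chromatography
Reagents that add atoms: none
Why: Fluoride cleaves the silyl enol ether far faster than the alkyl silyl ethers, and the resulting C6 ketone expels the bridge oxygen from C4a by E1cB elimination (the usual opening of 7-oxanorbornan-2-ones), which leaves the oxygen on C7 with its configuration and gives the C4a=C5 enone; acetic acid prevents acyl migration to the C7 alkoxide, and the two facial diastereomers are separated here.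

Step 14
Reactants: 26 enynyl cyclohexenone aldehyde
Product: 27 O8a-triethylsilyl O3'-tert-butyldimethylsilyl diethyl acetal of azaphilone D
Conditions: Ph3PAuN(SO2CF3)2 (5 mol %), H2O (5 equiv), THF, 25 °C
Reagents that add atoms: water, O
Why: The C1 carbonyl oxygen attacks the gold-activated alkyne 6-endo-dig at C3 (the δ-carbon of the C6 enone, also stabilised by the alkenyl group) and water captures the cyclic oxocarbenium ion, as in the hydrative cycloisomerisation of ortho-alkynyl benzaldehydes to isochromenols; C1 settles by anomeric equilibration.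

Step 15
Reactants: 27 O8a-triethylsilyl O3'-tert-butyldimethylsilyl diethyl acetal of azaphilone D
Product: 28 azaphilone D
Conditions: 48% aq HF, MeCN, 0 to 25 °C
Reagents that add atoms: water, O
Why: Aqueous HF cleaves both silyl ethers and hydrolyses the allylic diethyl acetal to the E enal, while the lactol equilibrates to the preferred 1R anomer (global deprotection).

**Compound list**
1 | ethyl 2-hydroxypropanoate (racemic) | CCOC(=O)C(C)O | starting material
2 | 2-hydroxy-N-methoxy-N-methylpropanamide (racemic) | CC(O)C(=O)N(C)OC | intermediate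
3 | 1,4-bis(trimethylsilyl)buta-1,3-diyne | C[Si](C)(C)C#CC#C[Si](C)(C)C | starting material
4 | lithium 4-(trimethylsilyl)buta-1,3-diyn-1-ide | [Li]C#CC#C[Si](C)(C)C | intermediate
5 | 2-hydroxy-7-(trimethylsilyl)hepta-4,6-diyn-3-one (racemic) | CC(O)C(=O)C#CC#C[Si](C)(C)C | intermediate
6 | 2-methyl-5-[(trimethylsilyl)ethynyl]furan-3(2H)-one (racemic) | CC1OC(C#C[Si](C)(C)C)=CC1=O | intermediate
7 | 3,3-diethoxyprop-1-yne | C#CC(OCC)OCC | starting material
8 | chlorobis(cyclopentadienyl)[(1E)-3,3-diethoxyprop-1-en-1-yl]zirconium | CCOC(OCC)/C=C/[Zr](Cl)(C1C=CC=C1)C1C=CC=C1 | intermediate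
9 | (1E)-3,3-diethoxy-1-iodoprop-1-ene | CCOC(OCC)/C=C/I | intermediate
10 | 5-ethynyl-2-methylfuran-3(2H)-one | CC1OC(C#C)=CC1=O | intermediate
11 | 5-[(3E)-5,5-diethoxypent-3-en-1-yn-1-yl]-2-methylfuran-3(2H)-one (racemic) | CCOC(OCC)/C=C/C#CC1=CC(=O)C(C)O1 | intermediate
12 | sodium 5-[(3E)-5,5-diethoxypent-3-en-1-yn-1-yl]-2-methylfuran-3-olate | Cc1oc(C#C/C=C/C(OCC)OCC)cc1[O-].[Na+] | intermediate
13 | tert-butyl({5-[(3E)-5,5-diethoxypent-3-en-1-yn-1-yl]-2-methylfuran-3-yl}oxy)dimethylsilane | Cc1oc(C#C/C=C/C(OCC)OCC)cc1O[Si](C)(C)C(C)(C)C | intermediate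
14 | cis-2-phenyl-1,3-dioxan-5-ol | O[C@H]1CO[C@@H](c2ccccc2)OC1 | starting material
15 | triethyl[(cis-2-phenyl-1,3-dioxan-5-yl)oxy]silane | CC[Si](CC)(CC)O[C@H]1CO[C@@H](c2ccccc2)OC1 | intermediate
16 | 2-[(triethylsilyl)oxy]propane-1,3-diol | CC[Si](CC)(CC)OC(CO)CO | intermediate
17 | (2E)-3-hydroxy-2-[(triethylsilyl)oxy]prop-2-enal (enol of 2-(triethylsilyloxy)malonaldehyde, OH cis to CHO) | O=C/C(O[Si](CC)(CC)CC)=C\O | intermediate
18 | (3R)-3-hydroxybutanoic acid | C[C@@H](O)CC(=O)O | starting material
19 | tert-butyldimethylsilyl (3R)-3-[(tert-butyldimethylsilyl)oxy]butanoate | C[C@@H](O[Si](C)(C)C(C)(C)C)CC(=O)O[Si](C)(C)C(C)(C)C | intermediate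
20 | (3R)-3-[(tert-butyldimethylsilyl)oxy]butanoic acid | C[C@@H](O[Si](C)(C)C(C)(C)C)CC(=O)O | intermediate
21 | (3R)-3-[(tert-butyldimethylsilyl)oxy]butanoyl chloride | C[C@@H](O[Si](C)(C)C(C)(C)C)CC(=O)Cl | intermediate
22 | lithium (1E)-3-oxo-2-[(triethylsilyl)oxy]prop-1-en-1-olate (chelated) | O=C/C(O[Si](CC)(CC)CC)=C\[O-].[Li+] | intermediate
23 | (1E)-3-oxo-2-[(triethylsilyl)oxy]prop-1-en-1-yl (3R)-3-[(tert-butyldimethylsilyl)oxy]butanoate (acyloxy cis to CHO) | O=C/C(O[Si](CC)(CC)CC)=C\OC(=O)C[C@@H](C)O[Si](C)(C)C(C)(C)C | intermediate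
24 | (3R)-3-[(tert-butyldimethylsilyl)oxy]butanoate of 3-endo-formyl-6-[(tert-butyldimethylsilyl)oxy]-4-[(3E)-5,5-diethoxypent-3-en-1-yn-1-yl]-1-methyl-3-exo-[(triethylsilyl)oxy]-7-oxabicyclo[2.2.1]hept-5-en-2-endo-ol (target enantiomeric series) | C[C@@H](O[Si](C)(C)C(C)(C)C)CC(=O)O[C@@H]1[C@](O[Si](CC)(CC)CC)(C=O)[C@]2(C#C/C=C/C(OCC)OCC)C=C(O[Si](C)(C)C(C)(C)C)[C@@]1(C)O2 | intermediate
25 | (3R)-3-[(tert-butyldimethylsilyl)oxy]butanoate of 3-endo-formyl-4-[(3E)-5,5-diethoxypent-3-en-1-yn-1-yl]-1-methyl-6-oxo-3-exo-[(triethylsilyl)oxy]-7-oxabicyclo[2.2.1]heptan-2-endo-ol | C[C@@H](O[Si](C)(C)C(C)(C)C)CC(=O)O[C@@H]1[C@](O[Si](CC)(CC)CC)(C=O)[C@]2(C#C/C=C/C(OCC)OCC)CC(=O)[C@@]1(C)O2 | intermediate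
26 | (3R)-3-[(tert-butyldimethylsilyl)oxy]butanoate of 2-formyl-6-hydroxy-6-methyl-5-oxo-3-[(3E)-5,5-diethoxypent-3-en-1-yn-1-yl]-2-[(triethylsilyl)oxy]cyclohex-3-en-1-ol (6-OH cis to 2-OSiEt3, both trans to the 1-acyloxy group; the 7S,8R,8aS series of the target) | C[C@@H](O[Si](C)(C)C(C)(C)C)CC(=O)O[C@@H]1[C@](O[Si](CC)(CC)CC)(C=O)C(=CC(=O)[C@@]1(C)O)C#C/C=C/C(OCC)OCC | intermediate
27 | azaphilone D carrying OSiEt3 on C8a, OSiMe2tBu on the butanoate and a diethyl acetal in place of the side-chain aldehyde | C[C@@H](O[Si](C)(C)C(C)(C)C)CC(=O)O[C@@H]1[C@@]2(O[Si](CC)(CC)CC)C(=CC(=O)[C@@]1(C)O)C=C(/C=C/C(OCC)OCC)O[C@H]2O | intermediate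
28 | azaphilone D | C[C@@H](O)CC(=O)O[C@@H]1[C@@]2(O)C(=CC(=O)[C@@]1(C)O)C=C(/C=C/C=O)O[C@H]2O | target

**Count and risks**
Total steps: 15. Longest linear sequence: 9 (steps 1, 2, 3, 5, 6, 12, 13, 14, 15).

Step 12. The two partners are both fairly electron-rich, so the cycloaddition may be slow; the formyl group may end up exo (wrong relation of C8/C8a to C7); the enol ester may lose its geometry on heating; the enal may react as an oxadiene; and no facial bias is built in. The fallback sets out from 11, 18 and 22 and comes back at 26; it ties the partners together before the cycloaddition. Furanone 11 is converted with NaN(SiMe3)2 and an excess of iPr2SiCl2 into the chlorosilyl furyl ether F1. Two equivalents of F1 silylate both oxygens of acid 18 to give the bis-silyl compound F2. Oxalyl chloride with catalytic DMF turns the silyl ester of F2 into the acid chloride F3 and returns one equivalent of F1. F3 acylates lithium enolate 22 as in step 11 to give the tethered furan–enal F4. Heating F4 in dilute toluene should give the bridged adduct F5 (a type 2 intramolecular Diels–Alder reaction): the seven-atom silyl acetal tether from the C6 oxygen reaches C8 most easily on the endo side, which places the cis formyl group endo and the C8a silyloxy group exo, and its stereocentre may also bias the furan face. Bu4NF/AcOH then removes the silicon bridge and opens the oxygen bridge to the hydroxy enone F6, and TBSCl/imidazole silylates its secondary hydroxyl to return to 26.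

Step 14. The cyclisation may take the 5-exo course onto C4, another oxygen (C7–OH, ester carbonyl) may attack the activated alkyne, or the acetal may be lost early under the Lewis-acidic conditions. The fallback sets out from 26 and comes back at 27; it replaces π-acid activation by nucleophilic hydration of the ynenone. Pyrrolidine adds in 1,6-fashion to C3 of 26 (the δ-carbon of the C6 enone) to give the dienaminone F7. Hydrolysis on wet silica gel or with aqueous oxalic acid releases the C3 ketone, whose dienol closes on the C1 aldehyde to give lactol 27.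

Step 15. The hindered tertiary silyl ether may be cleaved too slowly, and the dienol ether lactol may ionise at C1 and decompose under the acid needed. The fallback sets out from 26 and comes back at 28; it removes the silyl groups before ring B exists. Excess Bu4NF/AcOH converts 26 into the triol aldehyde F8. The gold-catalysed hydrative cyclisation of step 14 should then give the acetal lactol F9 (the aldehyde oxygen reaches C3 in the 6-endo mode more easily than the C8a hydroxyl does in the 5-endo mode). Pyridinium p-toluenesulfonate in wet acetone finally hydrolyses only the acetal to give 28.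

Further compounds
F1 | step 12 | chloro({5-[(3E)-5,5-diethoxypent-3-en-1-yn-1-yl]-2-methylfuran-3-yl}oxy)di(propan-2-yl)silane | Cc1oc(C#C/C=C/C(OCC)OCC)cc1O[Si](Cl)(C(C)C)C(C)C
F2 | step 12 | (3R)-3-hydroxybutanoic acid silylated on both oxygens by the furyloxydi(propan-2-yl)silyl group | Cc1oc(C#C/C=C/C(OCC)OCC)cc1O[Si](C(C)C)(C(C)C)O[C@H](C)CC(=O)O[Si](C(C)C)(C(C)C)Oc1cc(C#C/C=C/C(OCC)OCC)oc1C
F3 | step 12 | (3R)-3-{[(furyloxy)di(propan-2-yl)silyl]oxy}butanoyl chloride | Cc1oc(C#C/C=C/C(OCC)OCC)cc1O[Si](C(C)C)(C(C)C)O[C@H](C)CC(=O)Cl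
F4 | step 12 | silicon-tethered furan–enal: (1E)-3-oxo-2-[(triethylsilyl)oxy]prop-1-en-1-yl (3R)-3-{[(furyloxy)di(propan-2-yl)silyl]oxy}butanoate | Cc1oc(C#C/C=C/C(OCC)OCC)cc1O[Si](C(C)C)(C(C)C)O[C@H](C)CC(=O)O/C=C(\C=O)O[Si](CC)(CC)CC
F5 | step 12 | bridged cycloadduct with the di(propan-2-yl)silylene linking the C6 enol oxygen and the butanoate oxygen | C[C@@H]1CC(=O)O[C@@H]2[C@](O[Si](CC)(CC)CC)(C=O)[C@]3(C#C/C=C/C(OCC)OCC)C=C(O[Si](C(C)C)(C(C)C)O1)[C@@]2(C)O3
F6 | step 12 | hydroxy enone (26 without the tert-butyldimethylsilyl group) | C[C@@H](O)CC(=O)O[C@@H]1[C@](O[Si](CC)(CC)CC)(C=O)C(=CC(=O)[C@@]1(C)O)C#C/C=C/C(OCC)OCC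
F7 | step 14 | dienaminone from 1,6-addition of pyrrolidine to C3 of 26 | C[C@@H](O[Si](C)(C)C(C)(C)C)CC(=O)O[C@@H]1[C@](O[Si](CC)(CC)CC)(C=O)C(=CC(=O)[C@@]1(C)O)C=C(/C=C/C(OCC)OCC)N1CCCC1
F8 | step 15 | triol aldehyde (26 without both silyl groups) | C[C@@H](O)CC(=O)O[C@@H]1[C@](O)(C=O)C(=CC(=O)[C@@]1(C)O)C#C/C=C/C(OCC)OCC
F9 | step 15 | side-chain diethyl acetal of azaphilone D | C[C@@H](O)CC(=O)O[C@@H]1[C@@]2(O)C(=CC(=O)[C@@]1(C)O)C=C(/C=C/C(OCC)OCC)O[C@H]2O
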